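## Retrosynthetic overview

- The target comes from its 4-O-methyl ether by BBr3 demethylation. No ring is built: the indole and the pyrimidine are both bought intact.
- Key disconnection: indole C3–pyrimidine C5. Both carbons are inherently nucleophilic (indole C3; C5 is the α-carbon of the 4-aminopyrimidine amidine). C5 is polarity-inverted as a pyrimidin-5-yl(mesityl)iodonium salt, an aza-enolonium (heteroaryl cation) synthon, and delivered to the C3–H of unprotected 7-bromo-4-methoxyindole under Cu(OTf)2 catalysis.
- The iodonium salt comes from 2-bromo-5-iodopyrimidin-4-amine (mCPBA/TfOH, then mesitylene), which comes from 2-bromopyrimidin-4-amine (NIS).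
- No Pd, Li or Mg is used, so the 2-bromopyrimidine and 7-bromoindole C–Br bonds are never at risk; there is no N-protection and no prefunctionalisation of the indole.

Assumption: the target is achiral (no stereocentre, freely rotating biaryl axis), so no stereocontrol is needed; 2-bromopyrimidin-4-amine and 7-bromo-4-methoxy-1H-indole are taken as catalogue compounds.

## Route

Step 1
Reactants: 1 2-bromopyrimidin-4-amine
Product: 2 2-bromo-5-iodopyrimidin-4-amine
Conditions: NIS (1.15 equiv), DMF, 60 °C
Reagents that add atoms: N-iodosuccinimide, O=C1CCC(=O)N1I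
Why: Electrophilic aromatic iodination; the 4-amino group makes C5 the only nucleophilic ring carbon, so NIS iodinates there while C6 and the C2–Br bond are inert.

Step 2
Reactants: 2 2-bromo-5-iodopyrimidin-4-amine
Product: 4 (4-amino-2-bromopyrimidin-5-yl)(2,4,6-trimethylphenyl)iodonium trifluoromethanesulfonate, via bis(triflyloxy)iodopyrimidine 3 (not isolated)
Conditions: mCPBA (1.3 equiv), TfOH (4 equiv), DCE, 0 → 60 °C; then mesitylene (1.2 equiv), 0 °C → rt; Et2O precipitation
Reagents that add atoms: mesitylene, Cc1cc(C)cc(C)c1; trifluoromethanesulfonic acid, OS(=O)(=O)C(F)(F)F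
Why: One-pot oxidation–arylation synthesis of a diaryliodonium salt; excess TfOH N-protonates the aminopyrimidine and shields it from N-oxidation while mCPBA raises the aryl iodide to trivalent iodine, which then attacks mesitylene by electrophilic aromatic substitution to give the unsymmetrical salt with a non-transferable mesityl group.

Step 3
Reactants: 4 (4-amino-2-bromopyrimidin-5-yl)(2,4,6-trimethylphenyl)iodonium trifluoromethanesulfonate; 5 7-bromo-4-methoxy-1H-indole
Product: 6 2-bromo-5-(7-bromo-4-methoxy-1H-indol-3-yl)pyrimidin-4-amine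
Conditions: Cu(OTf)2 (10 mol%), 2,6-di-tert-butylpyridine (1.2 equiv), DCE, 40 °C, N2
Reagents that add atoms: none
Why: Proposed new method: the doubly ortho-substituted mesityl group stays on iodine, so monovalent copper (formed in situ from Cu(OTf)2) takes up the pyrimidin-5-yl group as a strongly electrophilic trivalent copper aryl, which the free indole attacks at C3 in a Friedel–Crafts-type step followed by rearomatisation and reductive elimination, joining two inherently nucleophilic carbons through the aza-enolonium character of the iodonium carbon and leaving both C–Br bonds untouched; the closest known reaction type is the copper-catalysed C3–H arylation of N–H indoles with diaryliodonium triflates.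

Step 4
Reactants: 6 2-bromo-5-(7-bromo-4-methoxy-1H-indol-3-yl)pyrimidin-4-amine
Product: 8 3-(4-amino-2-bromopyrimidin-5-yl)-7-bromo-1H-indol-4-ol, via aryloxydibromoborane 7 (not isolated)
Conditions: BBr3 (6 equiv), CH2Cl2, −78 °C → rt; then H2O, 0 °C
Reagents that add atoms: none
Why: Lewis-acid aryl methyl ether cleavage; BBr3 coordinates the methoxy oxygen and bromide removes the methyl group by SN2 to give the aryloxyborane that is hydrolysed on quench, the excess reagent covers complexation to the aminopyrimidine nitrogens, and the heteroaryl C–Br bonds can at worst undergo degenerate bromide exchange.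

## Compound list

1 | 2-bromopyrimidin-4-amine | Nc1nc(Br)ncc1 | starting material
2 | 2-bromo-5-iodopyrimidin-4-amine | Nc1nc(Br)ncc1I | intermediate
3 | 2-bromo-5-[bis(trifluoromethanesulfonyloxy)iodo]pyrimidin-4-amine | Nc1nc(Br)ncc1I(OS(=O)(=O)C(F)(F)F)OS(=O)(=O)C(F)(F)F | intermediate
4 | (4-amino-2-bromopyrimidin-5-yl)(2,4,6-trimethylphenyl)iodonium trifluoromethanesulfonate | Cc1cc(C)c([I+]c2cnc(Br)nc2N)c(C)c1.[O-]S(=O)(=O)C(F)(F)F | intermediate
5 | 7-bromo-4-methoxy-1H-indole | COc1ccc(Br)c2[nH]ccc12 | starting material
6 | 2-bromo-5-(7-bromo-4-methoxy-1H-indol-3-yl)pyrimidin-4-amine | COc1ccc(Br)c2[nH]cc(-c3cnc(Br)nc3N)c12 | intermediate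
7 | 2-bromo-5-[7-bromo-4-(dibromoboranyloxy)-1H-indol-3-yl]pyrimidin-4-amine | Nc1nc(Br)ncc1-c1c[nH]c2c(Br)ccc(OB(Br)Br)c12 | intermediate
8 | 3-(4-amino-2-bromopyrimidin-5-yl)-7-bromo-1H-indol-4-ol | Nc1nc(Br)ncc1-c1c[nH]c2c(Br)ccc(O)c12 | target

## Step count and risks

Total steps: 4. Longest linear sequence: 4 (1 → 2 → 4 → 6 → 8); indole 5 enters at step 3.

**Most likely to fail, with fallbacks**

Step 3 (key coupling). The risks are a sluggish or misdirected aryl transfer to the peri-hindered C3 and copper sequestration by the aminopyrimidine. The fallback reverses the roles of the two partners, so that the indole carries the trivalent iodine. It sets out from 5 and 1. Indole 5 is C3-iodanated with 1-acetoxy-1,2-benziodoxol-3(1H)-one and Zn(OTf)2 (20 mol%) in CH2Cl2 to give 1-(7-bromo-4-methoxy-1H-indol-3-yl)-1,2-benziodoxol-3(1H)-one F1, an indol-3-yl cation synthon. Amine 1 is acetylated (Ac2O, pyridine) to N-(2-bromopyrimidin-4-yl)acetamide F2. Amide-directed C5–H heteroarylation of F2 with F1 ([Cp*RhCl2]2, AgSbF6, DCE, 60 °C) gives N-[2-bromo-5-(7-bromo-4-methoxy-1H-indol-3-yl)pyrimidin-4-yl]acetamide F3. NH3 in MeOH at 0 °C removes the acetyl group and comes back to the route at 6.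

Step 2 (iodonium formation). The risks are N-oxidation or decomposition of the aminopyrimidine under peracid, and slow oxidation of the electron-poor iodide. The fallback avoids oxidising the heterocycle at all and sets out from 1, bypassing 2 and 3. Direct C5–H iodanation of 1 with [hydroxy(tosyloxy)iodo]mesitylene (from iodomesitylene diacetate and TsOH·H2O) in 2,2,2-trifluoroethanol brings in the trivalent iodine already bonded to mesityl. It gives (4-amino-2-bromopyrimidin-5-yl)(2,4,6-trimethylphenyl)iodonium 4-methylbenzenesulfonate F4. Anion metathesis with aqueous NaOTf comes back to the route at 4.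

Step 4 (demethylation). The risks are incomplete cleavage on the poly-basic substrate and loss of the air-sensitive 4-hydroxyindole product under strong Lewis acid. The fallback changes the protecting-group plan and sets out from 5. BBr3 demethylation at the simple indole stage gives 7-bromo-1H-indol-4-ol F5. TBSCl and imidazole in DMF give 7-bromo-4-[(tert-butyldimethylsilyl)oxy]-1H-indole F6. Coupling with 4 under the step 3 conditions gives 2-bromo-5-{7-bromo-4-[(tert-butyldimethylsilyl)oxy]-1H-indol-3-yl}pyrimidin-4-amine F7. KHF2 in MeOH at rt removes the silyl group and comes back to the route at 8.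

## Further compounds

F1 | step 3 | 1-(7-bromo-4-methoxy-1H-indol-3-yl)-1,2-benziodoxol-3(1H)-one | COc1ccc(Br)c2[nH]cc(I3OC(=O)c4ccccc34)c12
F2 | step 3 | N-(2-bromopyrimidin-4-yl)acetamide | CC(=O)Nc1ccnc(Br)n1
F3 | step 3 | N-[2-bromo-5-(7-bromo-4-methoxy-1H-indol-3-yl)pyrimidin-4-yl]acetamide | COc1ccc(Br)c2[nH]cc(-c3cnc(Br)nc3NC(C)=O)c12
F4 | step 2 | (4-amino-2-bromopyrimidin-5-yl)(2,4,6-trimethylphenyl)iodonium 4-methylbenzenesulfonate | Cc1cc(C)c([I+]c2cnc(Br)nc2N)c(C)c1.Cc1ccc(cc1)S(=O)(=O)[O-]
F5 | step 4 | 7-bromo-1H-indol-4-ol | Oc1ccc(Br)c2[nH]ccc12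
F6 | step 4 | 7-bromo-4-[(tert-butyldimethylsilyl)oxy]-1H-indole | CC(C)(C)[Si](C)(C)Oc1ccc(Br)c2[nH]ccc12
F7 | step 4 | 2-bromo-5-{7-bromo-4-[(tert-butyldimethylsilyl)oxy]-1H-indol-3-yl}pyrimidin-4-amine | CC(C)(C)[Si](C)(C)Oc1ccc(Br)c2[nH]cc(-c3cnc(Br)nc3N)c12
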